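**Retrosynthetic overview**
The strategy rests on the benzene ring of the tetrahydroisoquinoline: C4a (carrying the C4 methylene), C5 (carrying the bond to C1 of the naphthalene) and C6 (carrying OMe) are neighbours, the alkyl / aryl / blocked-ortho triad that a palladium–norbornene Catellani reaction writes onto 1-iodo-2,4-dimethoxybenzene.
Disconnections: N–Ts cleavage; C1–C8a by an N-sulfonyl Pictet–Spengler closure with formaldehyde; then C4a–C4 and C5–C(naphthyl) together in one three-component coupling of the iodoarene, (S)-2-methyl-1-tosylaziridine and a 1-naphthyl pinacol boronate.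
The naphthalene is made from 2-bromo-5-methoxybenzaldehyde by Stobbe benzannulation; the C3 stereocentre comes from L-alaninol.
Ring order: second naphthalene ring first, then the three-fragment union (no ring formed), and the nitrogen ring last.

Key step: step 10

Assumption: the target fixes only C3 (S) and leaves the biaryl axis undefined, so the product is taken as whatever mixture of atropisomers the coupling gives.

**Route**

Step 1
Reactants: 1 2-bromo-5-methoxybenzaldehyde; 2 diethyl succinate
Product: 3 (E)-4-(2-bromo-5-methoxyphenyl)-3-(ethoxycarbonyl)but-3-enoic acid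
Conditions: KOtBu (1.2 equiv), tBuOH, reflux; then aq. HCl
Reagents that add atoms: none
Why: Stobbe condensation: the succinate enolate adds to the aldehyde, the alkoxide lactonises, and base-induced opening of the paraconate should give the half-ester with the aryl group cis to the CH2CO2H arm, as the next closure requires.

Step 2
Reactants: 3 (E)-4-(2-bromo-5-methoxyphenyl)-3-(ethoxycarbonyl)but-3-enoic acid
Product: 5 ethyl 4-acetoxy-8-bromo-5-methoxy-2-naphthoate, via mixed acetic anhydride 4 (not isolated)
Conditions: Ac2O, NaOAc, reflux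
Reagents that add atoms: acetic anhydride, CC(=O)OC(C)=O
Why: Friedel–Crafts-type closure of the mixed anhydride onto the only free ortho carbon (the other bears Br), which is activated by the adjacent OMe, followed by in situ acetylation of the new naphthol; this is the standard Stobbe benzannulation.

Step 3
Reactants: 5 ethyl 4-acetoxy-8-bromo-5-methoxy-2-naphthoate
Product: 6 ethyl 8-bromo-4-hydroxy-5-methoxy-2-naphthoate
Conditions: NaOEt (1.2 equiv), EtOH, 0 °C to rt; then aq. HCl
Reagents that add atoms: none
Why: Base-mediated transesterification removes the aryl acetate rapidly, and ethoxide in ethanol leaves the ethyl ester unchanged.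

Step 4
Reactants: 6 ethyl 8-bromo-4-hydroxy-5-methoxy-2-naphthoate
Product: 7 ethyl 8-bromo-4,5-dimethoxy-2-naphthoate
Conditions: MeI, K2CO3, DMF, rt
Reagents that add atoms: iodomethane, CI
Why: Williamson O-methylation of the naphthoxide; the ester and the aryl bromide are inert to these conditions.

Step 5
Reactants: 7 ethyl 8-bromo-4,5-dimethoxy-2-naphthoate
Product: 8 (8-bromo-4,5-dimethoxynaphthalen-2-yl)methanol
Conditions: iBu2AlH (DIBAL-H, 2.5 equiv), CH2Cl2, −78 to 0 °C; aq. potassium sodium tartrate
Reagents that add atoms: none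
Why: Hydride reduction of the ester to the primary benzylic alcohol with a reagent that does not touch the aryl bromide at low temperature.

Step 6
Reactants: 8 (8-bromo-4,5-dimethoxynaphthalen-2-yl)methanol
Product: 9 1-bromo-7-(bromomethyl)-4,5-dimethoxynaphthalene
Conditions: PPh3, CBr4, CH2Cl2, 0 °C
Reagents that add atoms: carbon tetrabromide, BrC(Br)(Br)Br
Why: Appel reaction converts the benzylic alcohol into the bromide under neutral conditions that spare the acid-sensitive electron-rich naphthalene.

Step 7
Reactants: 9 1-bromo-7-(bromomethyl)-4,5-dimethoxynaphthalene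
Product: 10 1-bromo-4,5-dimethoxy-7-methylnaphthalene
Conditions: LiBHEt3, THF, 0 °C
Reagents that add atoms: none
Why: SN2 hydride displacement of the benzylic bromide is far faster than any reaction of LiBHEt3 with the aryl bromide at 0 °C, so only the CH2Br group should be reduced to CH3.

Step 8
Reactants: 10 1-bromo-4,5-dimethoxy-7-methylnaphthalene
Product: 11 2-(4,5-dimethoxy-7-methylnaphthalen-1-yl)-4,4,5,5-tetramethyl-1,3,2-dioxaborolane
Conditions: B2pin2, Pd(dppf)Cl2 (5 mol %), KOAc, 1,4-dioxane, 90 °C
Reagents that add atoms: bis(pinacolato)diboron, CC1(C)OB(OC1(C)C)B1OC(C)(C)C(C)(C)O1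
Why: Miyaura borylation of an aryl bromide; the weak base KOAc suppresses Suzuki homocoupling of the product.

Step 9
Reactants: 12 L-alaninol, (S)-2-aminopropan-1-ol
Product: 15 (S)-2-methyl-1-tosylaziridine, via N-tosyl-L-alaninol 13 (not isolated), via N,O-ditosyl-L-alaninol 14 (not isolated)
Conditions: TsCl (2.3 equiv), KOH, CH2Cl2/H2O, rt
Reagents that add atoms: p-toluenesulfonyl chloride, Cc1ccc(cc1)S(Cl)(=O)=O
Why: N- then O-sulfonylation followed by intramolecular SN2 displacement (3-exo-tet) at the primary carbon; the stereocentre is not the reacting carbon, so the S configuration is retained.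

Step 10
Reactants: 16 1-iodo-2,4-dimethoxybenzene; 15 (S)-2-methyl-1-tosylaziridine (2 equiv); 11 2-(4,5-dimethoxy-7-methylnaphthalen-1-yl)-4,4,5,5-tetramethyl-1,3,2-dioxaborolane (1.5 equiv)
Product: 17 N-[(2S)-1-[2-(4,5-dimethoxy-7-methylnaphthalen-1-yl)-3,5-dimethoxyphenyl]propan-2-yl]-4-methylbenzenesulfonamide
Conditions: Pd(OAc)2 (10 mol %), P(2-furyl)3 (25 mol %), norbornene (2 equiv), Cs2CO3 (3 equiv), MeCN/H2O (10:1), 80 °C
Reagents that add atoms: none
Why: Proposed new method: zerovalent palladium inserts into the C–I bond of 16, norbornene undergoes carbopalladation, and the single free ortho C–H is palladated to the aryl–norbornyl palladacycle of divalent palladium, which opens aziridine 15 at its CH2 carbon by SN2-type oxidative addition to tetravalent palladium and forms the aryl–CH2 bond by reductive elimination. With both ortho positions filled, norbornene is expelled by β-carbon elimination and the 2,6-disubstituted arylpalladium species of divalent palladium is intercepted by boronate 11 (transmetalation, reductive elimination), forming the biaryl bond at the former C–I carbon. The closest known reaction types are the Catellani ortho-alkylation of ortho-substituted aryl iodides with N-sulfonyl aziridines and the Catellani ortho-alkylation with ipso Suzuki termination; their combination with a hindered 1-naphthyl boronate is the untested part. No ring closes and no stereocentre is created: the aziridine is attacked only at CH2, so the S centre is carried over unchanged, and the biaryl axis forms without control. The step needs single ortho-alkylation, secured by the OMe at C2 of 16 blocking the second ortho site; opening at the unsubstituted aziridine carbon, secured by sterics; and Suzuki termination in preference to direct coupling of 16 or to intramolecular N-arylation giving a 2-methylindoline. Excess norbornene with the weakly donating P(2-furyl)3 should let insertion outrun transmetalation at the first arylpalladium stage, and excess boronate with aqueous carbonate should let transmetalation outrun C–N closure once norbornene has left.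

Step 11
Reactants: 17 N-[(2S)-1-[2-(4,5-dimethoxy-7-methylnaphthalen-1-yl)-3,5-dimethoxyphenyl]propan-2-yl]-4-methylbenzenesulfonamide; 18 formaldehyde (used as paraformaldehyde, 1.5 equiv)
Product: 20 (3S)-5-(4,5-dimethoxy-7-methylnaphthalen-1-yl)-6,8-dimethoxy-3-methyl-2-tosyl-1,2,3,4-tetrahydroisoquinoline, via N-hydroxymethyl sulfonamide 19 (not isolated)
Conditions: (CH2O)n, CF3CO2H, CH2Cl2, 0 °C to rt
Reagents that add atoms: none
Why: N-sulfonyl Pictet–Spengler reaction: the N-sulfonyliminium ion is attacked in a 6-endo-trig closure by the only free ring carbon ortho to the side chain, which is ortho to one OMe and para to the other; C1 is a CH2 group, so no stereocentre is formed and C3 is untouched.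

Step 12
Reactants: 20 (3S)-5-(4,5-dimethoxy-7-methylnaphthalen-1-yl)-6,8-dimethoxy-3-methyl-2-tosyl-1,2,3,4-tetrahydroisoquinoline
Product: 21 (3S)-5-(4,5-dimethoxy-7-methylnaphthalen-1-yl)-6,8-dimethoxy-3-methyl-1,2,3,4-tetrahydroisoquinoline (target)
Conditions: NaC10H8 (sodium naphthalenide, made from Na and naphthalene), DME, −78 °C; then H2O
Reagents that add atoms: none
Why: Reductive desulfonylation by single-electron transfer to the arenesulfonyl group cleaves the S–N bond at −78 °C, where the more electron-rich dimethoxynaphthalene and the benzylic C1–N bond should not be reduced; no bond to C3 is involved.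

**Compound list**
1 | 2-bromo-5-methoxybenzaldehyde | COc1ccc(Br)c(C=O)c1 | starting material
2 | diethyl succinate | CCOC(=O)CCC(=O)OCC | starting material
3 | (E)-4-(2-bromo-5-methoxyphenyl)-3-(ethoxycarbonyl)but-3-enoic acid | CCOC(=O)/C(CC(=O)O)=C/c1cc(OC)ccc1Br | intermediate
4 | mixed anhydride of acid 3 and acetic acid (not isolated) | CCOC(=O)/C(CC(=O)OC(C)=O)=C/c1cc(OC)ccc1Br | intermediate
5 | ethyl 4-acetoxy-8-bromo-5-methoxy-2-naphthoate | CCOC(=O)c1cc(OC(C)=O)c2c(OC)ccc(Br)c2c1 | intermediate
6 | ethyl 8-bromo-4-hydroxy-5-methoxy-2-naphthoate | CCOC(=O)c1cc(O)c2c(OC)ccc(Br)c2c1 | intermediate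
7 | ethyl 8-bromo-4,5-dimethoxy-2-naphthoate | CCOC(=O)c1cc(OC)c2c(OC)ccc(Br)c2c1 | intermediate
8 | (8-bromo-4,5-dimethoxynaphthalen-2-yl)methanol | OCc1cc(OC)c2c(OC)ccc(Br)c2c1 | intermediate
9 | 1-bromo-7-(bromomethyl)-4,5-dimethoxynaphthalene | BrCc1cc(OC)c2c(OC)ccc(Br)c2c1 | intermediate
10 | 1-bromo-4,5-dimethoxy-7-methylnaphthalene | COc1ccc(Br)c2cc(C)cc(OC)c12 | intermediate
11 | 2-(4,5-dimethoxy-7-methylnaphthalen-1-yl)-4,4,5,5-tetramethyl-1,3,2-dioxaborolane | COc1ccc(B2OC(C)(C)C(C)(C)O2)c2cc(C)cc(OC)c12 | intermediate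
12 | L-alaninol, (S)-2-aminopropan-1-ol | C[C@H](N)CO | starting material
13 | N-tosyl-L-alaninol (not isolated) | C[C@H](NS(=O)(=O)c1ccc(C)cc1)CO | intermediate
14 | N,O-ditosyl-L-alaninol (not isolated) | C[C@H](NS(=O)(=O)c1ccc(C)cc1)COS(=O)(=O)c1ccc(C)cc1 | intermediate
15 | (S)-2-methyl-1-tosylaziridine | C[C@H]1CN1S(=O)(=O)c1ccc(C)cc1 | intermediate
16 | 1-iodo-2,4-dimethoxybenzene | COc1ccc(I)c(OC)c1 | starting material
17 | N-[(2S)-1-[2-(4,5-dimethoxy-7-methylnaphthalen-1-yl)-3,5-dimethoxyphenyl]propan-2-yl]-4-methylbenzenesulfonamide | COc1cc(OC)c(-c2ccc(OC)c3c(OC)cc(C)cc23)c(C[C@H](C)NS(=O)(=O)c2ccc(C)cc2)c1 | intermediate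
18 | formaldehyde (used as paraformaldehyde) | C=O | starting material
19 | N-hydroxymethyl derivative of sulfonamide 17 (not isolated) | COc1cc(OC)c(-c2ccc(OC)c3c(OC)cc(C)cc23)c(C[C@H](C)N(CO)S(=O)(=O)c2ccc(C)cc2)c1 | intermediate
20 | (3S)-5-(4,5-dimethoxy-7-methylnaphthalen-1-yl)-6,8-dimethoxy-3-methyl-2-tosyl-1,2,3,4-tetrahydroisoquinoline | COc1cc(OC)c(-c2ccc(OC)c3c(OC)cc(C)cc23)c2c1CN(S(=O)(=O)c1ccc(C)cc1)[C@@H](C)C2 | intermediate
21 | (3S)-5-(4,5-dimethoxy-7-methylnaphthalen-1-yl)-6,8-dimethoxy-3-methyl-1,2,3,4-tetrahydroisoquinoline | COc1cc(OC)c(-c2ccc(OC)c3c(OC)cc(C)cc23)c2c1CN[C@@H](C)C2 | target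

**Step count and risks**
Total steps: 12. Longest linear sequence: 11 steps (steps 1 to 8, then 10, 11 and 12); step 9 is a one-step side branch.

Steps most likely to fail:

1. Step 10 (three-component Catellani coupling). The ipso termination may go astray: the tosylamide may close onto palladium to give an indoline, the boronate may couple with 16 before the norbornene relay, or the aziridine may be consumed by water or iodide before the palladacycle alkylates. The fallback uses only known reactions, sets out from aziridine 15 and boronate 11, and comes back at 17. Purchased 1-bromo-3,5-dimethoxybenzene F1 is converted with Mg in THF into 3,5-dimethoxyphenylmagnesium bromide F2. F2 opens 15 at its CH2 carbon under CuI catalysis (THF, −30 °C to rt) to give N-[(2S)-1-(3,5-dimethoxyphenyl)propan-2-yl]-4-methylbenzenesulfonamide F3. N-Bromosuccinimide in MeCN at 0 °C should brominate the ring carbon ortho to the side chain and para to a methoxy group, giving N-[(2S)-1-(2-bromo-3,5-dimethoxyphenyl)propan-2-yl]-4-methylbenzenesulfonamide F4. Suzuki coupling of F4 with 11 (Pd(OAc)2, SPhos, K3PO4, toluene/H2O, 100 °C) then gives 17.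

2. Step 11 (Pictet–Spengler closure). Formaldehyde-derived electrophiles may attack the electron-rich dimethoxynaphthalene or bridge two molecules faster than the ring closes. The fallback tethers the one-carbon unit to nitrogen, sets out from 17 and comes back at 21. Sodium naphthalenide (NaC10H8, DME, −78 °C) removes the tosyl group from the open-chain sulfonamide to give (2S)-1-[2-(4,5-dimethoxy-7-methylnaphthalen-1-yl)-3,5-dimethoxyphenyl]propan-2-amine F5. Refluxing ethyl formate gives N-[(2S)-1-[2-(4,5-dimethoxy-7-methylnaphthalen-1-yl)-3,5-dimethoxyphenyl]propan-2-yl]formamide F6. Bischler–Napieralski cyclodehydration (POCl3, MeCN, reflux) closes the ring at the same activated carbon to give (3S)-5-(4,5-dimethoxy-7-methylnaphthalen-1-yl)-6,8-dimethoxy-3-methyl-3,4-dihydroisoquinoline F7. NaBH4 in MeOH at 0 °C reduces the C=N bond to give 21; C1 becomes CH2, so no stereocentre arises.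

3. Step 12 (detosylation). Electron transfer may go into the naphthalene ring or cleave the benzylic C1–N bond instead of the S–N bond, or the cleavage may stall. The fallback replaces tosyl by a sulfonyl group that is removed without a reductant, sets out from 12 and comes back at 21. 2-Nitrobenzenesulfonyl chloride (Et3N, CH2Cl2, 0 °C) converts 12 into N-[(2S)-1-hydroxypropan-2-yl]-2-nitrobenzenesulfonamide F8. Mitsunobu closure (PPh3, DIAD, THF) gives (S)-2-methyl-1-(2-nitrophenylsulfonyl)aziridine F9. The coupling of step 10 with 16 and 11 should then give N-[(2S)-1-[2-(4,5-dimethoxy-7-methylnaphthalen-1-yl)-3,5-dimethoxyphenyl]propan-2-yl]-2-nitrobenzenesulfonamide F10. The closure of step 11 with 18 proceeds through the N-hydroxymethyl derivative of sulfonamide F10 F11 (not isolated) to (3S)-5-(4,5-dimethoxy-7-methylnaphthalen-1-yl)-6,8-dimethoxy-3-methyl-2-(2-nitrophenylsulfonyl)-1,2,3,4-tetrahydroisoquinoline F12. PhSH and K2CO3 in MeCN at rt cleave the sulfonamide by ipso attack of the thiolate and loss of SO2, giving 21.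

**Further compounds**
F1 | step 10 | 1-bromo-3,5-dimethoxybenzene (purchased) | COc1cc(Br)cc(OC)c1
F2 | step 10 | 3,5-dimethoxyphenylmagnesium bromide | COc1cc([Mg]Br)cc(OC)c1
F3 | step 10 | N-[(2S)-1-(3,5-dimethoxyphenyl)propan-2-yl]-4-methylbenzenesulfonamide | COc1cc(OC)cc(C[C@H](C)NS(=O)(=O)c2ccc(C)cc2)c1
F4 | step 10 | N-[(2S)-1-(2-bromo-3,5-dimethoxyphenyl)propan-2-yl]-4-methylbenzenesulfonamide | COc1cc(OC)c(Br)c(C[C@H](C)NS(=O)(=O)c2ccc(C)cc2)c1
F5 | step 11 | (2S)-1-[2-(4,5-dimethoxy-7-methylnaphthalen-1-yl)-3,5-dimethoxyphenyl]propan-2-amine | COc1cc(OC)c(-c2ccc(OC)c3c(OC)cc(C)cc23)c(C[C@H](C)N)c1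
F6 | step 11 | N-[(2S)-1-[2-(4,5-dimethoxy-7-methylnaphthalen-1-yl)-3,5-dimethoxyphenyl]propan-2-yl]formamide | COc1cc(OC)c(-c2ccc(OC)c3c(OC)cc(C)cc23)c(C[C@H](C)NC=O)c1
F7 | step 11 | (3S)-5-(4,5-dimethoxy-7-methylnaphthalen-1-yl)-6,8-dimethoxy-3-methyl-3,4-dihydroisoquinoline | COc1cc(OC)c(-c2ccc(OC)c3c(OC)cc(C)cc23)c2c1C=N[C@@H](C)C2
F8 | step 12 | N-[(2S)-1-hydroxypropan-2-yl]-2-nitrobenzenesulfonamide | C[C@H](NS(=O)(=O)c1ccccc1[N+](=O)[O-])CO
F9 | step 12 | (S)-2-methyl-1-(2-nitrophenylsulfonyl)aziridine | C[C@H]1CN1S(=O)(=O)c1ccccc1[N+](=O)[O-]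
F10 | step 12 | N-[(2S)-1-[2-(4,5-dimethoxy-7-methylnaphthalen-1-yl)-3,5-dimethoxyphenyl]propan-2-yl]-2-nitrobenzenesulfonamide | COc1cc(OC)c(-c2ccc(OC)c3c(OC)cc(C)cc23)c(C[C@H](C)NS(=O)(=O)c2ccccc2[N+](=O)[O-])c1
F11 | step 12 | N-hydroxymethyl derivative of sulfonamide F10 (not isolated) | COc1cc(OC)c(-c2ccc(OC)c3c(OC)cc(C)cc23)c(C[C@H](C)N(CO)S(=O)(=O)c2ccccc2[N+](=O)[O-])c1
F12 | step 12 | (3S)-5-(4,5-dimethoxy-7-methylnaphthalen-1-yl)-6,8-dimethoxy-3-methyl-2-(2-nitrophenylsulfonyl)-1,2,3,4-tetrahydroisoquinoline | COc1cc(OC)c(-c2ccc(OC)c3c(OC)cc(C)cc23)c2c1CN(S(=O)(=O)c1ccccc1[N+](=O)[O-])[C@@H](C)C2
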